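A direct plan would C-prenylate phloroacetophenone to A1, condense A1 with benzaldehyde to the chalcone A2, close ring C by an enantioselective oxa-Michael addition to (S)-6-prenylpinocembrin A3, and attach ring D last through an ortho-quinone methide.
Its weakest step would be the ring closure of A2: the two ortho-hydroxyls differ, so the closure site (6- or 8-prenyl flavanone) and the configuration at C-2 would both rest on a catalyst effect without precedent, and the closure is reversible.
Next would be the final benzylation, which would heat the enantioenriched, ring-opening-prone A3 with an amine-releasing reagent; this is the step least welcome on late material (racemisation through the chalcone, scrambling of the methylene bridge).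
Third, mono-prenylation in aqueous alkali and an aldol condensation on the free triphenol with excess amide base would cost material for little gain in complexity.

**Plan of the new route**
The retrosynthesis cuts C4–C4a (the aryl–acyl bond of ring C) first, then C8–CH2, then O1–C2 (an intermolecular SN2 on an open chain), then the O1–C8a and C6–prenyl bonds of a resorcinol bis-ether.
The feature used: in ring A, O-1 lies para to the prenylated C-6 and between C-8 and C-4a, so aryl ether 7 has a local mirror plane through O-1 and C-6 and its two carbons ortho to O-1 are equivalent.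
Once one of them (C-8) carries ring D, the other (C-4a) is the only aromatic C–H in rings A and D, and it sits six atoms from the carboxyl carbon.
Ring order: ring A (from resorcinol) and ring D are joined first; ring C closes last by C–C bond formation and never through a chalcone.
So no choice of closure site arises, C-2 comes from a commercial enantiopure alcohol by inversion and stays an ether carbon until ring C exists, and no quinone methide meets a flavanone.

Key step: step 7

Assumption: 1, 6 and 8 are taken as purchasable; 1 would otherwise be one methoxymethyl (MOM) protection step from resorcinol.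

Step 1
Reactants: 1 1,3-bis(methoxymethoxy)benzene; 2 1-bromo-3-methylbut-2-ene (prenyl bromide)
Product: 3 1,3-bis(methoxymethoxy)-2-(3-methylbut-2-en-1-yl)benzene
Conditions: n-BuLi (1.2 equiv), THF, 0 °C, 1 h; CuBr·SMe2 (10 mol %), 2 (1.3 equiv), −78 °C → rt
Reagents that add atoms: none
Why: Directed ortho-metalation, in which the two MOM ethers jointly direct lithiation to the carbon between them and the aryl metal is alkylated by prenyl bromide at its primary carbon (SN2), places the prenyl group on the future C-6 with no stereocentre formed.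

Step 2
Reactants: 3 1,3-bis(methoxymethoxy)-2-(3-methylbut-2-en-1-yl)benzene
Product: 5 3,5-bis(methoxymethoxy)-4-(3-methylbut-2-en-1-yl)phenol, via aryl pinacol boronate 4 (not isolated)
Conditions: [Ir(OMe)(cod)]2 (1.5 mol %), 4,4'-di-tert-butyl-2,2'-bipyridine (3 mol %), B2pin2 (1.0 equiv), THF, 60 °C; then aq. NaOH, H2O2 (30 %), 0 °C
Reagents that add atoms: hydrogen peroxide, OO (phenol oxygen of 5); bis(pinacolato)diboron, CC1(C)OB(OC1(C)C)B1OC(C)(C)C(C)(C)O1 (boryl group of intermediate 4 only)
Why: Sterically controlled iridium-catalysed aromatic C–H borylation should go to the only C–H that is not ortho to a substituent (para to the prenyl group), and oxidation of the C–B bond then gives the symmetric phenol whose oxygen becomes O-1, with the trisubstituted alkene expected to survive both operations.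

Step 3
Reactants: 5 3,5-bis(methoxymethoxy)-4-(3-methylbut-2-en-1-yl)phenol; 6 ethyl (3R)-3-hydroxy-3-phenylpropanoate
Product: 7 ethyl (3S)-3-[3,5-bis(methoxymethoxy)-4-(3-methylbut-2-en-1-yl)phenoxy]-3-phenylpropanoate
Conditions: PPh3 (1.5 equiv), diisopropyl azodicarboxylate (1.5 equiv), toluene, 0 °C → rt
Reagents that add atoms: none
Why: Mitsunobu etherification, in which the unhindered phenoxide displaces the alkoxyphosphonium group by SN2 with inversion, turns the (R)-alcohol into the (S)-ether carbon (the future C-2), while the nonpolar solvent and low temperature are chosen to hold back elimination to ethyl cinnamate.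

Step 4
Reactants: 8 1-(2,4,6-trihydroxy-3-methylphenyl)ethanone; 9 N,N-dimethylmethaniminium iodide (1.05 equiv)
Product: 10 1-{3-[(dimethylamino)methyl]-2,4,6-trihydroxy-5-methylphenyl}ethanone
Conditions: MeCN, 0 °C → rt, 2 h; aq. NaHCO3 to pH 7
Reagents that add atoms: none
Why: Mannich aminomethylation with a preformed iminium ion can only occur at the single unsubstituted carbon of the acylphloroglucinol, so one regioisomer should form and no stereocentre is created.

Step 5
Reactants: 7 ethyl (3S)-3-[3,5-bis(methoxymethoxy)-4-(3-methylbut-2-en-1-yl)phenoxy]-3-phenylpropanoate (1.5 equiv); 10 1-{3-[(dimethylamino)methyl]-2,4,6-trihydroxy-5-methylphenyl}ethanone (1.0 equiv, added in portions)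
Product: 12 ethyl (3S)-3-{2-[(3-acetyl-2,4,6-trihydroxy-5-methylphenyl)methyl]-3,5-bis(methoxymethoxy)-4-(3-methylbut-2-en-1-yl)phenoxy}-3-phenylpropanoate, via ortho-quinone methide 11 (not isolated)
Conditions: AcOH (5 equiv), 1,4-dioxane, 80 °C, N2
Reagents that add atoms: none
Why: Thermal loss of dimethylamine from the Mannich base gives ortho-quinone methide 11, which should alkylate (Friedel–Crafts-type Michael addition) one of the two equivalent ring carbons ortho to the ether oxygen of 7, each activated by three oxygens, so both sites give the same product, the excess of 7 limits double alkylation, and the ether stereocentre is untouched.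

Step 6
Reactants: 12 ethyl (3S)-3-{2-[(3-acetyl-2,4,6-trihydroxy-5-methylphenyl)methyl]-3,5-bis(methoxymethoxy)-4-(3-methylbut-2-en-1-yl)phenoxy}-3-phenylpropanoate
Product: 13 (3S)-3-{2-[(3-acetyl-2,4,6-trihydroxy-5-methylphenyl)methyl]-3,5-bis(methoxymethoxy)-4-(3-methylbut-2-en-1-yl)phenoxy}-3-phenylpropanoic acid
Conditions: LiOH (6 equiv), THF/MeOH/H2O, 0 °C → rt; 1 M HCl to pH 3, 0 °C
Reagents that add atoms: lithium hydroxide, [Li+].[OH-] (oxygen of the new carboxylic OH)
Why: Ester saponification should outrun β-elimination because the electron-rich aryloxide is a poor leaving group, and with both ring A oxygens capped the methylene bridge cannot be released by a base-induced retro-Michael reaction.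

Step 7
Reactants: 13 (3S)-3-{2-[(3-acetyl-2,4,6-trihydroxy-5-methylphenyl)methyl]-3,5-bis(methoxymethoxy)-4-(3-methylbut-2-en-1-yl)phenoxy}-3-phenylpropanoic acid
Product: 15 (2S)-8-[(3-acetyl-2,4,6-trihydroxy-5-methylphenyl)methyl]-5,7-bis(methoxymethoxy)-6-(3-methylbut-2-en-1-yl)-2-phenyl-2,3-dihydro-4H-chromen-4-one, via mixed trifluoroacetic anhydride 14 (not isolated)
Conditions: (CF3CO)2O (3 equiv), CH2Cl2 (0.02 M), −20 → 0 °C; then MeOH, aq. NaHCO3, 0 °C
Reagents that add atoms: trifluoroacetic anhydride, O=C(OC(=O)C(F)(F)F)C(F)(F)F (trifluoroacetyl group of intermediate 14 only)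
Why: Trifluoroacetic anhydride converts the acid into mixed anhydride 14, an acyl cation equivalent that attacks C-4a, the only unsubstituted carbon of ring A (ortho to O-1 and O-5, para to O-7), and the arenium ion rearomatises by loss of a proton (intramolecular Friedel–Crafts acylation). The closest known reaction type is the anhydride- or acid-mediated cyclisation of 3-aryloxypropanoic and 3-aryloxy-3-phenylpropanoic acids to chroman-4-ones and flavanones. Ring C closes in the 6-exo-trig mode at the acyl carbon, which gives the six-membered pyranone made of C-4a, C-8a, O-1, C-2, C-3 and C-4. No stereocentre is formed; C-2 is the (S)-ether carbon set in step 3, and it is kept only if C–O ionisation and β-elimination of the aryloxy group are avoided, which the low temperature, the weak acid released (CF3CO2H) and the high nucleophilicity of the trioxygenated ring should secure by making closure the faster process. The step needs site selectivity for C-4a over ipso attack at the benzylated C-8, over ring D and over the prenyl double bond: ring D has no free carbon, C-8 is quaternary and more hindered, and with O-5 and O-7 capped the prenyl group cannot close to a chroman. Phenolic trifluoroacetates that may form on ring D would be cleaved in the methanolic hydrogencarbonate quench.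

Step 8
Reactants: 15 (2S)-8-[(3-acetyl-2,4,6-trihydroxy-5-methylphenyl)methyl]-5,7-bis(methoxymethoxy)-6-(3-methylbut-2-en-1-yl)-2-phenyl-2,3-dihydro-4H-chromen-4-one
Product: 16 (2S)-8-[(3-acetyl-2,4,6-trihydroxy-5-methylphenyl)methyl]-5,7-dihydroxy-6-(3-methylbut-2-en-1-yl)-2-phenyl-2,3-dihydro-4H-chromen-4-one (target)
Conditions: 3 M aq. HCl/MeOH (1:5), 40 °C
Reagents that add atoms: none
Why: Acid-catalysed transacetalisation removes both MOM ethers under conditions in which a flavanone does not open to the chalcone, so C-2 should stay (S), and the short exposure to dilute acid is chosen so that the prenyl group does not cyclise onto the freed hydroxyls.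

**Compound list**
1 | 1,3-bis(methoxymethoxy)benzene | COCOc1cccc(OCOC)c1 | starting material
2 | 1-bromo-3-methylbut-2-ene (prenyl bromide) | CC(C)=CCBr | starting material
3 | 1,3-bis(methoxymethoxy)-2-(3-methylbut-2-en-1-yl)benzene | COCOc1cccc(OCOC)c1CC=C(C)C | intermediate
4 | 2-[3,5-bis(methoxymethoxy)-4-(3-methylbut-2-en-1-yl)phenyl]-4,4,5,5-tetramethyl-1,3,2-dioxaborolane (not isolated) | COCOc1cc(B2OC(C)(C)C(C)(C)O2)cc(OCOC)c1CC=C(C)C | intermediate
5 | 3,5-bis(methoxymethoxy)-4-(3-methylbut-2-en-1-yl)phenol | COCOc1cc(O)cc(OCOC)c1CC=C(C)C | intermediate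
6 | ethyl (3R)-3-hydroxy-3-phenylpropanoate | CCOC(=O)C[C@@H](O)c1ccccc1 | starting material
7 | ethyl (3S)-3-[3,5-bis(methoxymethoxy)-4-(3-methylbut-2-en-1-yl)phenoxy]-3-phenylpropanoate | CCOC(=O)C[C@H](Oc1cc(OCOC)c(CC=C(C)C)c(OCOC)c1)c1ccccc1 | intermediate
8 | 1-(2,4,6-trihydroxy-3-methylphenyl)ethanone | CC(=O)c1c(O)cc(O)c(C)c1O | starting material
9 | N,N-dimethylmethaniminium iodide | C=[N+](C)C.[I-] | starting material
10 | 1-{3-[(dimethylamino)methyl]-2,4,6-trihydroxy-5-methylphenyl}ethanone | CC(=O)c1c(O)c(C)c(O)c(CN(C)C)c1O | intermediate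
11 | 4-acetyl-3,5-dihydroxy-2-methyl-6-methylidenecyclohexa-2,4-dien-1-one (ortho-quinone methide, not isolated) | CC(=O)C1=C(O)C(=C)C(=O)C(C)=C1O | intermediate
12 | ethyl (3S)-3-{2-[(3-acetyl-2,4,6-trihydroxy-5-methylphenyl)methyl]-3,5-bis(methoxymethoxy)-4-(3-methylbut-2-en-1-yl)phenoxy}-3-phenylpropanoate | CCOC(=O)C[C@H](Oc1cc(OCOC)c(CC=C(C)C)c(OCOC)c1Cc1c(O)c(C)c(O)c(C(C)=O)c1O)c1ccccc1 | intermediate
13 | (3S)-3-{2-[(3-acetyl-2,4,6-trihydroxy-5-methylphenyl)methyl]-3,5-bis(methoxymethoxy)-4-(3-methylbut-2-en-1-yl)phenoxy}-3-phenylpropanoic acid | OC(=O)C[C@H](Oc1cc(OCOC)c(CC=C(C)C)c(OCOC)c1Cc1c(O)c(C)c(O)c(C(C)=O)c1O)c1ccccc1 | intermediate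
14 | (3S)-3-{2-[(3-acetyl-2,4,6-trihydroxy-5-methylphenyl)methyl]-3,5-bis(methoxymethoxy)-4-(3-methylbut-2-en-1-yl)phenoxy}-3-phenylpropanoic trifluoroacetic anhydride (not isolated) | O=C(C[C@H](Oc1cc(OCOC)c(CC=C(C)C)c(OCOC)c1Cc1c(O)c(C)c(O)c(C(C)=O)c1O)c1ccccc1)OC(=O)C(F)(F)F | intermediate
15 | (2S)-8-[(3-acetyl-2,4,6-trihydroxy-5-methylphenyl)methyl]-5,7-bis(methoxymethoxy)-6-(3-methylbut-2-en-1-yl)-2-phenyl-2,3-dihydro-4H-chromen-4-one | CC(=O)c1c(O)c(C)c(O)c(Cc2c(OCOC)c(CC=C(C)C)c(OCOC)c3c2O[C@H](c2ccccc2)CC3=O)c1O | intermediate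
16 | (2S)-8-[(3-acetyl-2,4,6-trihydroxy-5-methylphenyl)methyl]-5,7-dihydroxy-6-(3-methylbut-2-en-1-yl)-2-phenyl-2,3-dihydro-4H-chromen-4-one | CC(=O)c1c(O)c(C)c(O)c(Cc2c(O)c(CC=C(C)C)c(O)c3c2O[C@H](c2ccccc2)CC3=O)c1O | target

**Step count**
Total: 8 steps. Longest linear sequence: 7 steps (steps 1, 2, 3, 5, 6, 7, 8).

**Steps most likely to fail**

Step 7. The activated acid may lose the aryloxy group by β-elimination and re-close through a cinnamoyl intermediate, which would erode the configuration at C-2. The trifluoroacetic acid released may also strip a MOM group or hydrate the prenyl group before the ring has closed. The fallback sets out from 13 and comes back at 15. The acid 13 would be coupled with dimethylamine (2 M in THF, EDC·HCl, HOBt cat.) to the N,N-dimethylamide F1. POCl3 in MeCN at 0 °C would turn F1 into the chloroiminium salt F2, which should close onto C-4a to the cyclic iminium salt F3 (intramolecular Vilsmeier–Haack ketone synthesis). Cold water would hydrolyse F3 to 15. The electrophile is then an iminium carbon instead of an acyl cation equivalent.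

Step 5. The capped, hindered arene may attack the quinone methide too slowly, so that the quinone methide is diverted to cycloaddition with the prenyl double bond or to self-condensation, or a second alkylation consumes the last ring carbon. The fallback sets out from 7 and comes back at 12, with the polarity reversed. Compound 7 would be aminomethylated with 9 (MeCN, 60 °C; NaHCO3 work-up) at one of its two equivalent carbons to the benzylic amine F4. F4 would be quaternised with MeI to the trimethylammonium iodide F5. F5 would then C-benzylate the only free ring carbon of 8 (NaHCO3, MeCN/H2O, 50 °C) to give 12.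

Step 3. The activated β-hydroxy ester may eliminate to ethyl cinnamate, or ionise at the benzylic carbon and lose enantiopurity. The fallback sets out from 5 and comes back at 13, so that steps 3 and 6 are bypassed.
- Iridium-catalysed enantioselective allylic etherification of 5 with methyl (E)-cinnamyl carbonate would give the branched allyl ether F6. The catalyst would be [Ir(cod)Cl]2 with the enantiomer of the O,O'-(1,1'-binaphthalene-2,2'-diyl) N,N-bis(1-phenylethyl)phosphoramidite ligand that delivers the (S)-ether, in THF at rt.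
- 9-BBN should hydroborate the vinyl group in preference to the trisubstituted prenyl alkene to give the alkylborane F7, which NaOH/H2O2 would oxidise to the primary alcohol F8.
- TEMPO (cat.) and PhI(OAc)2 in MeCN/H2O would give the acid F9.
- Benzylation of F9 with 10 under the conditions of step 5 would give 13.

**Further compounds**
F1 | step 7 | (3S)-3-{2-[(3-acetyl-2,4,6-trihydroxy-5-methylphenyl)methyl]-3,5-bis(methoxymethoxy)-4-(3-methylbut-2-en-1-yl)phenoxy}-N,N-dimethyl-3-phenylpropanamide | CN(C)C(=O)C[C@H](Oc1cc(OCOC)c(CC=C(C)C)c(OCOC)c1Cc1c(O)c(C)c(O)c(C(C)=O)c1O)c1ccccc1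
F2 | step 7 | N-[(3S)-3-{2-[(3-acetyl-2,4,6-trihydroxy-5-methylphenyl)methyl]-3,5-bis(methoxymethoxy)-4-(3-methylbut-2-en-1-yl)phenoxy}-1-chloro-3-phenylpropylidene]-N-methylmethanaminium dichlorophosphate | C[N+](C)=C(Cl)C[C@H](Oc1cc(OCOC)c(CC=C(C)C)c(OCOC)c1Cc1c(O)c(C)c(O)c(C(C)=O)c1O)c1ccccc1.[O-]P(=O)(Cl)Cl
F3 | step 7 | N-[(2S)-8-[(3-acetyl-2,4,6-trihydroxy-5-methylphenyl)methyl]-5,7-bis(methoxymethoxy)-6-(3-methylbut-2-en-1-yl)-2-phenyl-2,3-dihydro-4H-chromen-4-ylidene]-N-methylmethanaminium chloride | CC(=O)c1c(O)c(C)c(O)c(Cc2c(OCOC)c(CC=C(C)C)c(OCOC)c3c2O[C@H](c2ccccc2)CC3=[N+](C)C)c1O.[Cl-]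
F4 | step 5 | ethyl (3S)-3-{2-[(dimethylamino)methyl]-3,5-bis(methoxymethoxy)-4-(3-methylbut-2-en-1-yl)phenoxy}-3-phenylpropanoate | CCOC(=O)C[C@H](Oc1cc(OCOC)c(CC=C(C)C)c(OCOC)c1CN(C)C)c1ccccc1
F5 | step 5 | 1-{2-[(1S)-3-ethoxy-3-oxo-1-phenylpropoxy]-4,6-bis(methoxymethoxy)-5-(3-methylbut-2-en-1-yl)phenyl}-N,N,N-trimethylmethanaminium iodide | CCOC(=O)C[C@H](Oc1cc(OCOC)c(CC=C(C)C)c(OCOC)c1C[N+](C)(C)C)c1ccccc1.[I-]
F6 | step 3 | 1,3-bis(methoxymethoxy)-2-(3-methylbut-2-en-1-yl)-5-{[(1S)-1-phenylprop-2-en-1-yl]oxy}benzene | C=C[C@H](Oc1cc(OCOC)c(CC=C(C)C)c(OCOC)c1)c1ccccc1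
F7 | step 3 | 9-{(3S)-3-[3,5-bis(methoxymethoxy)-4-(3-methylbut-2-en-1-yl)phenoxy]-3-phenylpropyl}-9-borabicyclo[3.3.1]nonane | B1(CC[C@H](Oc2cc(OCOC)c(CC=C(C)C)c(OCOC)c2)c2ccccc2)C2CCCC1CCC2
F8 | step 3 | (3S)-3-[3,5-bis(methoxymethoxy)-4-(3-methylbut-2-en-1-yl)phenoxy]-3-phenylpropan-1-ol | OCC[C@H](Oc1cc(OCOC)c(CC=C(C)C)c(OCOC)c1)c1ccccc1
F9 | step 3 | (3S)-3-[3,5-bis(methoxymethoxy)-4-(3-methylbut-2-en-1-yl)phenoxy]-3-phenylpropanoic acid | OC(=O)C[C@H](Oc1cc(OCOC)c(CC=C(C)C)c(OCOC)c1)c1ccccc1
A1 | direct plan | 1-[2,4,6-trihydroxy-3-(3-methylbut-2-en-1-yl)phenyl]ethanone | CC(=O)c1c(O)cc(O)c(CC=C(C)C)c1O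
A2 | direct plan | (E)-3-phenyl-1-[2,4,6-trihydroxy-3-(3-methylbut-2-en-1-yl)phenyl]prop-2-en-1-one | CC(C)=CCc1c(O)cc(O)c(C(=O)/C=C/c2ccccc2)c1O
A3 | direct plan | (2S)-5,7-dihydroxy-6-(3-methylbut-2-en-1-yl)-2-phenyl-2,3-dihydro-4H-chromen-4-one | CC(C)=CCc1c(O)cc2O[C@H](c3ccccc3)CC(=O)c2c1O
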